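## Retrosynthetic overview

1. The target is a (2S)-flavanone. Ring C is opened at O1–C2 (retro-oxa-Michael) to the free 2',4',6'-trihydroxy-3',5'-diprenylchalcone. The forward closure is a catalyst-controlled, chalcone-isomerase-type cyclisation that sets C2 in the last step.
2. Ring A of that chalcone is symmetric, so either ortho-OH closes to the same 5,7-dihydroxy-6,8-diprenyl pattern. No protecting groups are needed and there is no regiochemical question.
3. The chalcone Cα=Cβ bond comes from a polyanion aldol condensation of 3,5-diprenylphloroacetophenone with 2,2-dimethylchromene-6-carbaldehyde.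
4. The chromene pyran ring (ring D) comes from oxa-6π electrocyclisation of a vinylogous ortho-quinone methide, made from 4-hydroxybenzaldehyde and a prenal C5 unit. The ketone comes from double C-prenylation of phloroacetophenone.
5. Ring order: rings A and B are bought, ring D is formed first (step 2), ring C is formed last (step 4).

Assumption: C2 reads as (S) from the SMILES (O1 > C1' > C3 > H). The facial sense of the new step 4 cannot be derived with certainty. It is checked by ECD (2S: negative band near 290 nm, positive near 330 nm). The quinine- and quinidine-derived pseudo-enantiomers of the catalyst are equally available.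

## Route

**Step 1**
Reactants: 1 1-(2,4,6-trihydroxyphenyl)ethanone (phloroacetophenone); 2 1-bromo-3-methylbut-2-ene (prenyl bromide)
Product: 3 1-[2,4,6-trihydroxy-3,5-bis(3-methylbut-2-en-1-yl)phenyl]ethanone
Conditions: 2 (2.1 equiv), KOH (2.2 equiv), degassed H2O, Ar, 0 °C to rt, 16 h
Reagents that add atoms: prenyl bromide (compound 2), CC(C)=CCBr
Why: This is a double electrophilic aromatic C-prenylation (phenoxide C-alkylation, the laboratory counterpart of aromatic prenyltransferases), in which water solvates the phenoxide oxygens so the ambident acylphloroglucinol anion attacks the soft allylic bromide through its only two free ring carbons, about two equivalents of bromide limit geminal over-alkylation, and no stereocentre is formed.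

**Step 2**
Reactants: 4 4-hydroxybenzaldehyde; 5 1,1-diethoxy-3-methylbut-2-ene (prenal diethyl acetal)
Product: 7 2,2-dimethyl-2H-chromene-6-carbaldehyde, via ortho-quinone methide 6 (not isolated)
Conditions: 5 (1.5 equiv), 3-picoline (0.25 equiv), p-xylene, 140 °C, 24 h, EtOH distilled off
Reagents that add atoms: 1,1-diethoxy-3-methylbut-2-ene (compound 5), CCOC(OCC)C=C(C)C
Why: This is a thermal chromenylation of a phenol in which the acetal-derived oxocarbenium ion C-alkylates either equivalent ortho carbon, loss of the second ethanol gives the vinylogous ortho-quinone methide 6 (the species an oxidative cyclase makes from an ortho-prenylphenol), 6 closes by oxa-6π electrocyclisation with rearomatisation of ring B, the picoline/acetal protocol tolerates para-acceptor phenols, and no stereocentre is formed.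

**Step 3**
Reactants: 3 1-[2,4,6-trihydroxy-3,5-bis(3-methylbut-2-en-1-yl)phenyl]ethanone; 7 2,2-dimethyl-2H-chromene-6-carbaldehyde
Product: 9 (E)-3-(2,2-dimethyl-2H-chromen-6-yl)-1-[2,4,6-trihydroxy-3,5-bis(3-methylbut-2-en-1-yl)phenyl]prop-2-en-1-one, via aldol adduct 8 (not isolated)
Conditions: LiN(SiMe3)2 (4.1 equiv), THF, Ar, −78 to 0 °C; 7 (1.1 equiv), −78 °C to rt; poured into cold 1 M HCl (pH 2), fast extraction, crystallisation at −20 °C
Reagents that add atoms: none
Why: This is a Claisen–Schmidt aldol condensation run without protecting groups on the lithium tetra-anion (three phenoxides plus the methyl ketone enolate), in which only the enolate carbon adds to the non-enolisable aldehyde, aldolate 8 loses LiOH by E1cB on warming to give the (E)-enone, the open chain is the stable form while ring A is fully ionised, the fast cold acid quench delivers neutral 9 before it can close, and no stereocentre survives.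

**Step 4**
Reactants: 9 (E)-3-(2,2-dimethyl-2H-chromen-6-yl)-1-[2,4,6-trihydroxy-3,5-bis(3-methylbut-2-en-1-yl)phenyl]prop-2-en-1-one
Product: 10 (2S)-2-(2,2-dimethyl-2H-chromen-6-yl)-5,7-dihydroxy-6,8-bis(3-methylbut-2-en-1-yl)-2,3-dihydro-4H-chromen-4-one (target)
Conditions: N-[3,5-bis(trifluoromethyl)phenyl]thiourea of 9-amino-9-deoxy-9-epi-quinine or 9-amino-9-deoxy-9-epi-quinidine (10 mol %, pseudo-enantiomer chosen for the 2S configuration of 10), toluene (0.05 M), Ar, −25 °C, 72 h; cold filtration through acid-washed silica; recrystallisation to raise the ee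
Reagents that add atoms: none
Why: Proposed new method: this is an organocatalytic copy of the chalcone isomerase reaction (enantioselective 6-endo-trig intramolecular oxa-Michael addition) on the free, unactivated chalcone; the quinuclidine nitrogen takes a proton from the acidic acylphloroglucinol and holds the phenoxide as a tight chiral ion pair in toluene; the thiourea N–H pair binds the carbonyl/enolate oxygen as the hydrogen-bond network of the enzyme does; the spectator ortho-OH locks the aryl ketone in plane by its internal hydrogen bond and supplies the second point of activation that known methods get from an added α-ester; the other ortho-oxygen therefore adds to one face of Cβ and sets C2 as (S) before the ammonium ion protonates C3; ring A is symmetric so both ortho-oxygens give the same product, neutral 9 should be inert in cold toluene so little racemic background is expected, and closure of a 2',6'-dihydroxychalcone is strongly downhill so the reversal that erodes ee with simple 2'-hydroxychalcones is suppressed; the closest known reaction types are the cinchona amine-thiourea cyclisation of α-(tert-butoxycarbonyl)-2'-hydroxychalcones to flavanones and the cinchona ammonium phenoxide ion-pair cyclisation of 2'-hydroxychalcone.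

## Compound list

| No. | Name | SMILES | Role |
|---|---|---|---|
| 1 | 1-(2,4,6-trihydroxyphenyl)ethanone | CC(=O)c1c(O)cc(O)cc1O | starting material |
| 2 | 1-bromo-3-methylbut-2-ene | CC(C)=CCBr | starting material |
| 3 | 1-[2,4,6-trihydroxy-3,5-bis(3-methylbut-2-en-1-yl)phenyl]ethanone | CC(=O)c1c(O)c(CC=C(C)C)c(O)c(CC=C(C)C)c1O | intermediate |
| 4 | 4-hydroxybenzaldehyde | O=Cc1ccc(O)cc1 | starting material |
| 5 | 1,1-diethoxy-3-methylbut-2-ene | CCOC(OCC)C=C(C)C | starting material |
| 6 | (3Z)-3-(3-methylbut-2-en-1-ylidene)-4-oxocyclohexa-1,5-diene-1-carbaldehyde (ortho-quinone methide, not isolated) | O=CC1=C/C(=C/C=C(C)C)C(=O)C=C1 | intermediate |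
| 7 | 2,2-dimethyl-2H-chromene-6-carbaldehyde | CC1(C)C=Cc2cc(C=O)ccc2O1 | intermediate |
| 8 | 3-(2,2-dimethyl-2H-chromen-6-yl)-3-hydroxy-1-[2,4,6-trihydroxy-3,5-bis(3-methylbut-2-en-1-yl)phenyl]propan-1-one (racemic, lithium salt in the flask, not isolated) | CC(C)=CCc1c(O)c(CC=C(C)C)c(O)c(C(=O)CC(O)c2ccc3c(c2)C=CC(C)(C)O3)c1O | intermediate |
| 9 | (E)-3-(2,2-dimethyl-2H-chromen-6-yl)-1-[2,4,6-trihydroxy-3,5-bis(3-methylbut-2-en-1-yl)phenyl]prop-2-en-1-one | CC(C)=CCc1c(O)c(CC=C(C)C)c(O)c(C(=O)/C=C/c2ccc3c(c2)C=CC(C)(C)O3)c1O | intermediate |
| 10 | (2S)-2-(2,2-dimethyl-2H-chromen-6-yl)-5,7-dihydroxy-6,8-bis(3-methylbut-2-en-1-yl)-2,3-dihydro-4H-chromen-4-one | CC(C)=CCc1c(O)c(CC=C(C)C)c2c(c1O)C(=O)C[C@@H](c1ccc3c(c1)C=CC(C)(C)O3)O2 | target |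

## Step count and risks

Total step count: 4. Longest linear sequence: 3 (steps 1, 3, 4 or steps 2, 3, 4).

The steps most likely to fail are, in order, step 4, step 3 and step 2.

**Risk 1, step 4.** The ee may be low because the very reactive 2',6'-dihydroxychalcone closes without the catalyst, or because the ring reopens. The fallback replaces asymmetric catalysis by resolution with recycling.
- It sets out from 9, which is closed without stereocontrol (NaOAc, EtOH, reflux) to the racemic flavanone F1.
- F1 is separated by preparative supercritical-fluid chromatography on an amylose tris(3,5-dimethylphenylcarbamate) phase into 10 and the (2R)-flavanone F2.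
- F2 is reopened in aqueous KOH/EtOH and poured into cold HCl, which returns it to 9 for another pass.
- The route is rejoined at 10.

**Risk 2, step 3.** The tetra-anion may be too insoluble or too unreactive, LiN(SiMe3)2 may consume 7 as its N-silyl imine, or 9 may close during work-up. The fallback gives up the protecting-group-free polyanion.
- It sets out from 3, which is treated with MOMCl (2.2 equiv) and iPr2NEt in CH2Cl2. This gives the hydrogen-bond-spared 1-[2-hydroxy-4,6-bis(methoxymethoxy)-3,5-bis(3-methylbut-2-en-1-yl)phenyl]ethanone F3.
- An ordinary Claisen–Schmidt condensation of F3 with 7 (KOH, EtOH/H2O, rt) gives the bis-MOM chalcone F4.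
- Dilute HCl in MeOH at rt removes both acetals, and the route is rejoined at 9.

**Risk 3, step 2.** The electron-poor phenol may be C-alkylated too slowly, so that the acetal decomposes first. The fallback makes the same ortho-quinone methide by oxidation instead of condensation.
- It sets out from 4, which is C-prenylated with 2 in aqueous KOH at rt to 4-hydroxy-3-(3-methylbut-2-en-1-yl)benzaldehyde F5.
- DDQ (1.1 equiv, 1,4-dioxane, reflux) abstracts the benzylic hydride to give 6, which electrocyclises as before.
- The route is rejoined at 7.

## Further compounds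

F1 | step 4 | racemic 2-(2,2-dimethyl-2H-chromen-6-yl)-5,7-dihydroxy-6,8-bis(3-methylbut-2-en-1-yl)-2,3-dihydro-4H-chromen-4-one | CC(C)=CCc1c(O)c(CC=C(C)C)c2c(c1O)C(=O)CC(c1ccc3c(c1)C=CC(C)(C)O3)O2
F2 | step 4 | (2R)-2-(2,2-dimethyl-2H-chromen-6-yl)-5,7-dihydroxy-6,8-bis(3-methylbut-2-en-1-yl)-2,3-dihydro-4H-chromen-4-one | CC(C)=CCc1c(O)c(CC=C(C)C)c2c(c1O)C(=O)C[C@H](c1ccc3c(c1)C=CC(C)(C)O3)O2
F3 | step 3 | 1-[2-hydroxy-4,6-bis(methoxymethoxy)-3,5-bis(3-methylbut-2-en-1-yl)phenyl]ethanone | CC(=O)c1c(O)c(CC=C(C)C)c(OCOC)c(CC=C(C)C)c1OCOC
F4 | step 3 | (E)-3-(2,2-dimethyl-2H-chromen-6-yl)-1-[2-hydroxy-4,6-bis(methoxymethoxy)-3,5-bis(3-methylbut-2-en-1-yl)phenyl]prop-2-en-1-one | COCOc1c(CC=C(C)C)c(O)c(C(=O)/C=C/c2ccc3c(c2)C=CC(C)(C)O3)c(OCOC)c1CC=C(C)C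
F5 | step 2 | 4-hydroxy-3-(3-methylbut-2-en-1-yl)benzaldehyde | CC(C)=CCc1cc(C=O)ccc1O
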